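(The readings are calculated from invented constants, and the scatter is random.)

The free catalyst in this flask is single-handed and the charge was a racemate, so I took the symmetric case as my zero: perfect selection turns the left-handed half of the charge, 50.0 %, into left-handed product and leaves the right-handed substrate alone.

| flask | left-handed substrate | right-handed substrate | partner | free catalyst | remark | time |
|---|---|---|---|---|---|---|
| autumn | 0.38 M | 0.38 M | 1.1 equiv | 0.61 mol% | the very flask that is asked about, followed so far |  |
| flask | 0.38 M | 0.38 M | 1.10 equiv | 0.61 mol% |  | 10 h |

autumn run (percent of the left-handed substrate and right-handed substrate together charged)

| time / h | left-handed product / % | left-handed substrate / % |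
|---|---|---|
| 0.833 | 40.2 | 10.4 |
| 1.50 | 41.9 | 8.6 |
| 2.50 | 42.6 | 7.0 |
| 3.00 | 43.2 | 7.2 |
| 4.00 | 43.6 | 7.2 |
| 5.00 | 43.0 | 6.4 |
| 6.00 | 43.6 | 6.8 |

(scatter of a reading: 0.3 percentage points)

- free catalyst is single-handed; left-handed substrate and right-handed substrate are mirror images of each other, charged as a racemate, each of them at the stated concentration
- left-handed product taken out counts as made
- additions bring no volume worth counting

- blue: at 10 h take out 90 % of the left-handed product then present, then wait 20 h
- ochre: change nothing and wait 20 h more
- red: at 10 h add free catalyst, 50.0 % of the amount charged, then wait 20 h
- grey: at 10 h add partner, 50.0 % of the amount charged, then wait 20 h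

- left-handed product, in percent of the left-handed substrate and right-handed substrate together first charged, at 10 h
- what to do for the largest gain in left-handed product; "none" if nothing gains more than 2 percentage points (blue / ochre / red / grey / none)
- left-handed product present, with what was taken out counted in, in percent of the left-handed substrate and right-handed substrate together first charged, after ochre
- left-handed product present, with what was taken out counted in, in percent of the left-handed substrate and right-handed substrate together first charged, after red

The last autumn reading of left-handed product and left-handed substrate summed to 50.4 %, close to that zero, so I read the left-handed substrate as going over to product. But product flattened from 3.00 h on at 43.4 %, with left-handed substrate still reading 6.8 %, so something had stopped the flask. The charged c(partner), 0.418 M, is 55.0 % on the same scale, which is more than the zero. So I kept one number, the partner gap, partner charged less left-handed product at the plateau, both in percent of the substrates charged: 12 percentage points. That is more than the left-handed substrate still reading, so a stall by partner needs a path these two columns do not show, and they cannot tell it from a stall by catalyst. I committed to the plateau, 43.4 % at 10 h.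

The forecast gave 43.4 % at 10 h, 43.5 % after ochre and 47 % after red, and it chose red, holding that “Dying catalyst fits better”.

This flask gave 43.2 % at 10 h, and the answer to the choice was none, with grey gaining 1.7 points and red 0 points.

    partner + free catalyst + left-handed substrate → free catalyst + left-handed product (k = 1.91 /M²/s)
    partner + free catalyst + right-handed substrate → free catalyst + right-handed product (k = 0.0655 /M²/s)
    free catalyst → spent catalyst (k = 7.61 × 10⁻⁵ /s)
    partner → decomposed reagent (k = 1.22 × 10⁻⁴ /s)

Free partner, the limiting reagent of this flask, stood at 0.0108 % of its charge at 10.0 h. The partner gap on the flask's value was 12 points, against 3.30 % as right-handed product and 8.51 % as decomposed reagent. In the neighbour flask with 4.40 equiv of partner, left-handed product stood at 50.0 %, and the same gap, told as a concentration, was 1.29 M.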